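**Plan**

Retrosynthesis: first C11–H, which comes from a C11 peroxyhemiketal. Next the O–O bridge is removed together with both C–O bonds by rejoining C8–C11, so the 1,2-dioxane (O, O, C8, C9, C10, C11) contracts to a cyclobutanol and the 14-membered carbocycle to a 12-membered one. Then C11–C12 (alkenyl iodide + cyclobutanone), C8–C9 (cyclopropanol-to-cyclobutanone shift), C1–C14 and the C17 methylene (conjugate addition/aminomethylation of a butenolide), C1–C2 (alkynylation of an enal) and C7=C8 (olefination of a geranyl-derived aldehyde).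
Enabling feature: the two peroxide carbons C8 (methyl-bearing, fully substituted) and C11 (allylic to C12=C13) are 1,4-related through C9–C10. A C8–C11 bond therefore gives a cyclobutanol whose alkoxy radical can cleave only towards tertiary C8; strain release lets O2 bridge C8 and C11 and enlarges the 12-membered ring to the cembrane ring in the same event.
Forward: open chain (C2–C7 from geranyl acetate, C8–C11 as an alkenylcyclopropanol) → butenolide → trans α-methylene lactone → Z alkenyl iodide → cyclobutanone → 12-membered carbocycle (Ni/Cr closure at C11–C12) → 14-membered ring and 1,2-dioxane in one operation → deoxygenation at C11.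
Stereochemistry: C2 from catalytic asymmetric alkynylation, C1 from anti conjugate addition to the butenolide, C7 from Shi epoxidation, C8 from face-selective O2 capture next to C7, C11 from hydride delivery to the cis-bridged peroxycarbenium ion; 3E from geraniol, 12Z from the iodo-Wittig reaction.

Key step: step 15

Remark: all intermediates are numbered as the cembrane skeleton of the target (C1 lactone β-carbon, C2 lactone O–CH, C7 acetoxy carbon, C8 and C11 peroxide carbons, C15–C17 methylene lactone).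

**Route**

Step 1
Reactants: 1 geranyl acetate
Product: 2 (2E)-3-methyl-6-oxohex-2-en-1-yl acetate
Conditions: O3 (1.0 equiv), pyridine, CH2Cl2, −78 °C; then Me2S
Reagents that add atoms: ozone, [O-][O+]=O
Why: Chemoselective ozonolysis: the remote trisubstituted alkene is more electron-rich than the one deactivated by the allylic acetate and should be cleaved first, giving the C7 aldehyde; no stereocenter is formed.

Step 2
Reactants: 2 (2E)-3-methyl-6-oxohex-2-en-1-yl acetate; 3 ethyl 2-[bis(2,2,2-trifluoroethoxy)phosphoryl]propanoate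
Product: 4 ethyl (2Z,6E)-8-acetoxy-2,6-dimethylocta-2,6-dienoate
Conditions: KN(SiMe3)2, 18-crown-6, THF, −78 °C
Reagents that add atoms: none
Why: Still–Gennari olefination: fast elimination from the kinetic adduct of the electron-poor phosphonate should give the Z enoate (C7=C8), a geometry that is erased again in step 15 and is chosen only because it leads to the ketol diastereomer that a Grob opening (reserve route) would need.

Step 3
Reactants: 4 ethyl (2Z,6E)-8-acetoxy-2,6-dimethylocta-2,6-dienoate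
Product: 5 1-[(2Z,6E)-8-hydroxy-6-methylocta-2,6-dien-2-yl]cyclopropan-1-ol
Conditions: EtMgBr (6 equiv, slow addition), Ti(OiPr)4 (30 mol%), THF, 0 °C → rt; aq. NH4Cl
Reagents that add atoms: ethylmagnesium bromide, CC[Mg]Br
Why: Kulinkovich cyclopropanation: the titanacyclopropane formed from EtMgBr and Ti(OiPr)4 acts as a 1,2-dicarbanion towards the ester carbonyl and should give the 1-alkenylcyclopropanol (C9, C10, C11) with the trisubstituted conjugated alkene intact, while the acetate is consumed in the same way and frees the C2 alcohol.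

Step 4
Reactants: 5 1-[(2Z,6E)-8-hydroxy-6-methylocta-2,6-dien-2-yl]cyclopropan-1-ol
Product: 6 (2E,6Z)-7-(1-hydroxycyclopropyl)-3-methylocta-2,6-dienal
Conditions: MnO2 (activated, excess), CH2Cl2, rt
Reagents that add atoms: none
Why: Allylic oxidation with MnO2 is selective for the primary allylic alcohol, the tertiary cyclopropanol having no carbinol hydrogen, and the 3E geometry should be retained.

Step 5
Reactants: 6 (2E,6Z)-7-(1-hydroxycyclopropyl)-3-methylocta-2,6-dienal
Product: 7 (2E,6Z)-3-methyl-7-[1-(triethylsilyloxy)cyclopropyl]octa-2,6-dienal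
Conditions: Et3SiOTf, 2,6-lutidine, CH2Cl2, −78 °C
Reagents that add atoms: triethylsilyl trifluoromethanesulfonate, CC[Si](CC)(CC)OS(=O)(=O)C(F)(F)F
Why: Silyl protection of the tertiary cyclopropanol with a silyl triflate and a hindered base, which shields it from the bases and oxidants of steps 6–11 (homoenolate opening, oxidative ring cleavage).

Step 6
Reactants: 7 (2E,6Z)-3-methyl-7-[1-(triethylsilyloxy)cyclopropyl]octa-2,6-dienal; 8 methyl propiolate
Product: 9 methyl (4R,5E,9Z)-4-hydroxy-6-methyl-10-[1-(triethylsilyloxy)cyclopropyl]undeca-5,9-dien-2-ynoate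
Conditions: Me2Zn, (S,S)-ProPhenol [2,6-bis{[(2S)-2-(hydroxydiphenylmethyl)pyrrolidin-1-yl]methyl}-4-methylphenol, 20 mol%], Ph3P=O (40 mol%), toluene, 0 °C
Reagents that add atoms: none
Why: Zinc–ProPhenol-catalysed asymmetric alkynylation of an enal: the dinuclear zinc catalyst binds the aldehyde and the alkynylzinc derived from 8 and should deliver the alkynyl group to the Si face, which sets C2 (4R in 9); the ligand antipode is the one expected to give this sense with enals and would be exchanged if the sense proved opposite.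

Step 7
Reactants: 9 methyl (4R,5E,9Z)-4-hydroxy-6-methyl-10-[1-(triethylsilyloxy)cyclopropyl]undeca-5,9-dien-2-ynoate
Product: 11 (5S)-5-{(1E,5Z)-2-methyl-6-[1-(triethylsilyloxy)cyclopropyl]hepta-1,5-dien-1-yl}furan-2(5H)-one, via cis-hydroxy enoate 10 (not isolated)
Conditions: H2 (1 atm), Pd/CaCO3 poisoned with Pb(OAc)2, quinoline, EtOAc, rt; then silica gel, CH2Cl2, rt
Reagents that add atoms: none
Why: cis-Selective semihydrogenation of the ynoate on lead-poisoned palladium should stop at the Z enoate, whose γ-hydroxyl lactonises to the butenolide (acyl substitution) without touching C2 or the trisubstituted alkenes.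

Step 8
Reactants: 11 (5S)-5-{(1E,5Z)-2-methyl-6-[1-(triethylsilyloxy)cyclopropyl]hepta-1,5-dien-1-yl}furan-2(5H)-one
Product: 15 (4S,5R)-4-ethenyl-3-methylidene-5-{(1E,5Z)-2-methyl-6-[1-(triethylsilyloxy)cyclopropyl]hepta-1,5-dien-1-yl}oxolan-2-one, via silyl ketene acetal 12 (not isolated), via Mannich base 13 (not isolated), via ammonium iodide 14 (not isolated)
Conditions: CH2=CHMgBr, CuBr·SMe2 (10 mol%), Me3SiCl, THF, −78 °C; then [CH2=NMe2]I, −78 °C → rt; concentrate; MeI, MeOH, rt; aq. NaHCO3, CH2Cl2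
Reagents that add atoms: vinylmagnesium bromide, C=C[Mg]Br; dimethyl(methylidene)ammonium iodide, C=[N+](C)C.[I-]
Why: Copper-catalysed conjugate addition of the vinyl Grignard reagent to the butenolide should occur anti to the C2 substituent and set C1 (trans lactone), the silyl ketene acetal is aminomethylated by the iminium salt (Mannich reaction), and N-methylation/E1cB elimination installs the exocyclic methylene group.

Step 9
Reactants: 15 (4S,5R)-4-ethenyl-3-methylidene-5-{(1E,5Z)-2-methyl-6-[1-(triethylsilyloxy)cyclopropyl]hepta-1,5-dien-1-yl}oxolan-2-one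
Product: 16 (4S,5R)-4-(2-hydroxyethyl)-3-methylidene-5-{(1E,5Z)-2-methyl-6-[1-(triethylsilyloxy)cyclopropyl]hepta-1,5-dien-1-yl}oxolan-2-one
Conditions: 9-BBN, THF, 0 °C → rt; then NaBO3·4H2O, H2O, rt
Reagents that add atoms: sodium perborate, O=BO[O-].[Na+]
Why: Hydroboration–oxidation: 9-BBN should add only to the monosubstituted vinyl group (anti-Markovnikov), leaving the trisubstituted alkenes and the electron-poor methylene lactone, and perborate oxidises the borane without epoxidising the acrylate.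

Step 10
Reactants: 16 (4S,5R)-4-(2-hydroxyethyl)-3-methylidene-5-{(1E,5Z)-2-methyl-6-[1-(triethylsilyloxy)cyclopropyl]hepta-1,5-dien-1-yl}oxolan-2-one
Product: 17 2-[(2R,3S)-4-methylidene-2-{(1E,5Z)-2-methyl-6-[1-(triethylsilyloxy)cyclopropyl]hepta-1,5-dien-1-yl}-5-oxooxolan-3-yl]acetaldehyde
Conditions: Dess–Martin periodinane, NaHCO3, CH2Cl2, 0 °C → rt
Reagents that add atoms: none
Why: Dess–Martin oxidation of the primary alcohol under buffered, non-basic conditions should give the C13 aldehyde without conjugate addition or epimerisation at C1.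

Step 11
Reactants: 17 2-[(2R,3S)-4-methylidene-2-{(1E,5Z)-2-methyl-6-[1-(triethylsilyloxy)cyclopropyl]hepta-1,5-dien-1-yl}-5-oxooxolan-3-yl]acetaldehyde; 18 ethyltriphenylphosphonium iodide
Product: 22 (4S,5R)-4-[(2Z)-3-iodobut-2-en-1-yl]-3-methylidene-5-{(1E,5Z)-2-methyl-6-[1-(triethylsilyloxy)cyclopropyl]hepta-1,5-dien-1-yl}oxolan-2-one, via ylide 19 (not isolated), via iodophosphonium salt 20 (not isolated), via iodo ylide 21 (not isolated)
Conditions: 18, n-BuLi, THF, 0 °C; I2, −78 °C; NaN(SiMe3)2, −78 °C; then 17, −78 → −20 °C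
Reagents that add atoms: iodine, II
Why: Stork–Zhao-type Wittig olefination: the α-iodo ylide made in the flask should add to the aldehyde at −78 °C faster than to the methylene lactone and collapse through the cis-oxaphosphetane to the Z alkenyl iodide (iodine cis to C14), which fixes the 12Z geometry.

Step 12
Reactants: 22 (4S,5R)-4-[(2Z)-3-iodobut-2-en-1-yl]-3-methylidene-5-{(1E,5Z)-2-methyl-6-[1-(triethylsilyloxy)cyclopropyl]hepta-1,5-dien-1-yl}oxolan-2-one
Product: 24 (4S,5R)-5-{(1E,5S)-5-hydroxy-2-methyl-5-[(1R)-1-methyl-2-oxocyclobutyl]pent-1-en-1-yl}-4-[(2Z)-3-iodobut-2-en-1-yl]-3-methylideneoxolan-2-one, via epoxide 23 (not isolated)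
Conditions: L-fructose-derived Shi ketone (1,2:4,5-di-O-isopropylidene-β-L-erythro-2,3-hexodiulo-2,6-pyranose, 30 mol%), KHSO5 (as 2KHSO5·KHSO4·K2SO4), K2CO3, Bu4NHSO4, MeCN/CH2(OMe)2/aq. Na2B4O7, 0 °C; then HF·pyridine, THF, 0 °C
Reagents that add atoms: potassium peroxymonosulfate, OOS(=O)(=O)[O-].[K+]
Why: Shi asymmetric epoxidation (spiro transition state of the chiral dioxirane) should oxidise the only electron-rich alkene, C7=C8, from the face that gives 7S with the L-fructose-derived ketone, and HF·pyridine then removes the silyl group and triggers the semipinacol ring expansion in which a cyclopropane C–C bond migrates to the tertiary epoxide carbon C8 anti to the departing oxygen, so that C7–O keeps its configuration while C8 (R here) is only temporary.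

Step 13
Reactants: 24 (4S,5R)-5-{(1E,5S)-5-hydroxy-2-methyl-5-[(1R)-1-methyl-2-oxocyclobutyl]pent-1-en-1-yl}-4-[(2Z)-3-iodobut-2-en-1-yl]-3-methylideneoxolan-2-one
Product: 25 (1S,4E)-5-{(2R,3S)-3-[(2Z)-3-iodobut-2-en-1-yl]-4-methylidene-5-oxooxolan-2-yl}-4-methyl-1-[(1R)-1-methyl-2-oxocyclobutyl]pent-4-en-1-yl acetate
Conditions: Ac2O, pyridine, DMAP (cat.), CH2Cl2, 0 °C
Reagents that add atoms: acetic anhydride, CC(=O)OC(C)=O
Why: Acylation of the secondary alcohol (DMAP catalysis); the α-quaternary ketol cannot eliminate, and retro-aldol cleavage is disfavoured because it would generate a strained cyclobutanone enolate.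

Step 14
Reactants: 25 (1S,4E)-5-{(2R,3S)-3-[(2Z)-3-iodobut-2-en-1-yl]-4-methylidene-5-oxooxolan-2-yl}-4-methyl-1-[(1R)-1-methyl-2-oxocyclobutyl]pent-4-en-1-yl acetate
Product: 26 (1S,2R,3E,7S,8R,12Z)-7-acetoxy-11-hydroxy-8,11-cyclocembra-3,12,15(17)-trien-16,2-olide (C8–C11 bond: cyclobutanol fused to the 12-membered carbocycle; C11 epimers)
Conditions: CrCl2 (6 equiv), NiCl2 (2 mol%), DMSO/THF, rt, syringe-pump addition to 2 mM
Reagents that add atoms: none
Why: Nozaki–Hiyama–Kishi reaction: zerovalent nickel inserts into the C–I bond with retention of the Z geometry, transmetalation gives a trivalent alkenylchromium species that should add only to the strained, aldehyde-like cyclobutanone (lactone and acetate are inert) under high dilution, closing the 12-membered carbocycle at C11–C12; the new carbinol centre C11 forms as a mixture that does not matter because C11 and C8 are both planarised in step 15.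

Step 15
Reactants: 26 (1S,2R,3E,7S,8R,12Z)-7-acetoxy-11-hydroxy-8,11-cyclocembra-3,12,15(17)-trien-16,2-olide
Product: 28 (1S,2R,3E,7S,8R,11S,12Z)-7-acetoxy-8,11-epidioxy-11-hydroxycembra-3,12,15(17)-trien-16,2-olide, via hydroperoxy enone 27 (not isolated)
Conditions: Co(acac)2 (20 mol%), O2 (1 atm, saturated solution), MeCN, 40 °C
Reagents that add atoms: dioxygen, O=O
Why: Co(acac)2/O2 should convert the tertiary cyclobutanol into a trivalent cobalt alkoxide that releases the alkoxy radical; β-scission of the strained C8–C11 bond (the bond shared by the four- and twelve-membered rings) is the only cleavage that gives a tertiary radical and a conjugated enone, so the 12-membered carbocycle opens to the 14-membered cembrane ring, the C8 radical is trapped by triplet O2 and the peroxyl radical is reduced to the hydroperoxide 27. The closest known reaction type is the cobalt-catalysed aerobic oxidative ring expansion of cyclobutanols to 1,2-dioxan-3-ols. The 1,2-dioxane is closed by 6-exo-trig addition of the C8 hydroperoxide to the C11 carbonyl (peroxyhemiketalisation), whereas the 14-membered carbocycle is not closed but unveiled by two-carbon enlargement of the bicyclo[10.2.0] frame. C8 is set in the O2-capture step: the radical is planar (the C8 configuration of 26 is erased) and oxygen is expected to enter anti to the C7–OAc bond in the extended C6–C7–C8–C9 conformer (β-acyloxy C–O bond aligned with the singly occupied orbital), giving 8R, the relative configuration of a trans-epoxide opening; the hemiketal centre C11 follows from the need for a cis bridge over the ten-carbon chain and is replaced in step 16. The step needs regioselective scission (secured by tertiary C8 against primary C10), O2 capture faster than transannular radical addition to the enone or the acrylate (secured by O2 saturation), tolerance of the trisubstituted alkenes and the methylene lactone (no hydride source is present), and C8 facial selectivity, which rests only on 1,2-induction from C7 and is the weak point.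

Step 16
Reactants: 28 (1S,2R,3E,7S,8R,11S,12Z)-7-acetoxy-8,11-epidioxy-11-hydroxycembra-3,12,15(17)-trien-16,2-olide
Product: 29 (1S,2R,3E,7S,8R,11S,12Z)-7-acetoxy-8,11-epidioxycembra-3,12,15(17)-trien-16,2-olide (target)
Conditions: Et3SiH, BF3·OEt2, CH2Cl2, −78 → −40 °C
Reagents that add atoms: none
Why: Silane reduction of a peroxyketal: BF3 ionises the tertiary C11–OH to a peroxycarbenium ion conjugated with C12=C13, and Et3SiH should deliver hydride to C11 from the face away from the ten-carbon bridge, giving the cis-bridged 1,2-dioxane (11S) with the O–O bond, the acetate and the methylene lactone untouched.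

**Compound list**

1 | geranyl acetate, (2E)-3,7-dimethylocta-2,6-dien-1-yl acetate | CC(C)=CCC/C(C)=C/COC(C)=O | starting material
2 | (2E)-3-methyl-6-oxohex-2-en-1-yl acetate | O=CCC/C(C)=C/COC(C)=O | intermediate
3 | ethyl 2-[bis(2,2,2-trifluoroethoxy)phosphoryl]propanoate | CCOC(=O)C(C)P(=O)(OCC(F)(F)F)OCC(F)(F)F | starting material
4 | ethyl (2Z,6E)-8-acetoxy-2,6-dimethylocta-2,6-dienoate | CCOC(=O)/C(C)=C\CC/C(C)=C/COC(C)=O | intermediate
5 | 1-[(2Z,6E)-8-hydroxy-6-methylocta-2,6-dien-2-yl]cyclopropan-1-ol | OC/C=C(\C)CC/C=C(/C)C1(O)CC1 | intermediate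
6 | (2E,6Z)-7-(1-hydroxycyclopropyl)-3-methylocta-2,6-dienal | O=C/C=C(\C)CC/C=C(/C)C1(O)CC1 | intermediate
7 | (2E,6Z)-3-methyl-7-[1-(triethylsilyloxy)cyclopropyl]octa-2,6-dienal | O=C/C=C(\C)CC/C=C(/C)C1(O[Si](CC)(CC)CC)CC1 | intermediate
8 | methyl propiolate | C#CC(=O)OC | starting material
9 | methyl (4R,5E,9Z)-4-hydroxy-6-methyl-10-[1-(triethylsilyloxy)cyclopropyl]undeca-5,9-dien-2-ynoate | COC(=O)C#C[C@H](O)/C=C(\C)CC/C=C(/C)C1(O[Si](CC)(CC)CC)CC1 | intermediate
10 | methyl (2Z,4S,5E,9Z)-4-hydroxy-6-methyl-10-[1-(triethylsilyloxy)cyclopropyl]undeca-2,5,9-trienoate | COC(=O)/C=C\[C@H](O)/C=C(\C)CC/C=C(/C)C1(O[Si](CC)(CC)CC)CC1 | intermediate (not isolated)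
11 | (5S)-5-{(1E,5Z)-2-methyl-6-[1-(triethylsilyloxy)cyclopropyl]hepta-1,5-dien-1-yl}furan-2(5H)-one | O=C1O[C@H](/C=C(\C)CC/C=C(/C)C2(O[Si](CC)(CC)CC)CC2)C=C1 | intermediate
12 | (4S,5S)-4-ethenyl-5-{(1E,5Z)-2-methyl-6-[1-(triethylsilyloxy)cyclopropyl]hepta-1,5-dien-1-yl}-2-(trimethylsilyloxy)-4,5-dihydrofuran | C1=C(O[Si](C)(C)C)O[C@H](/C=C(\C)CC/C=C(/C)C2(O[Si](CC)(CC)CC)CC2)[C@H]1C=C | intermediate (not isolated)
13 | (3RS,4S,5S)-3-[(dimethylamino)methyl]-4-ethenyl-5-{(1E,5Z)-2-methyl-6-[1-(triethylsilyloxy)cyclopropyl]hepta-1,5-dien-1-yl}oxolan-2-one | CN(C)CC1C(=O)O[C@H](/C=C(\C)CC/C=C(/C)C2(O[Si](CC)(CC)CC)CC2)[C@H]1C=C | intermediate (not isolated)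
14 | 1-[(4S,5S)-4-ethenyl-2-oxo-5-{(1E,5Z)-2-methyl-6-[1-(triethylsilyloxy)cyclopropyl]hepta-1,5-dien-1-yl}oxolan-3-yl]-N,N,N-trimethylmethanaminium iodide (C3 epimers) | C[N+](C)(C)CC1C(=O)O[C@H](/C=C(\C)CC/C=C(/C)C2(O[Si](CC)(CC)CC)CC2)[C@H]1C=C.[I-] | intermediate (not isolated)
15 | (4S,5R)-4-ethenyl-3-methylidene-5-{(1E,5Z)-2-methyl-6-[1-(triethylsilyloxy)cyclopropyl]hepta-1,5-dien-1-yl}oxolan-2-one | C=C1C(=O)O[C@H](/C=C(\C)CC/C=C(/C)C2(O[Si](CC)(CC)CC)CC2)[C@H]1C=C | intermediate
16 | (4S,5R)-4-(2-hydroxyethyl)-3-methylidene-5-{(1E,5Z)-2-methyl-6-[1-(triethylsilyloxy)cyclopropyl]hepta-1,5-dien-1-yl}oxolan-2-one | C=C1C(=O)O[C@H](/C=C(\C)CC/C=C(/C)C2(O[Si](CC)(CC)CC)CC2)[C@H]1CCO | intermediate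
17 | 2-[(2R,3S)-4-methylidene-2-{(1E,5Z)-2-methyl-6-[1-(triethylsilyloxy)cyclopropyl]hepta-1,5-dien-1-yl}-5-oxooxolan-3-yl]acetaldehyde | C=C1C(=O)O[C@H](/C=C(\C)CC/C=C(/C)C2(O[Si](CC)(CC)CC)CC2)[C@H]1CC=O | intermediate
18 | ethyltriphenylphosphonium iodide | CC[P+](c1ccccc1)(c1ccccc1)c1ccccc1.[I-] | starting material
19 | ethylidenetriphenylphosphorane | CC=P(c1ccccc1)(c1ccccc1)c1ccccc1 | intermediate (not isolated)
20 | (1-iodoethyl)triphenylphosphonium iodide | CC(I)[P+](c1ccccc1)(c1ccccc1)c1ccccc1.[I-] | intermediate (not isolated)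
21 | (1-iodoethylidene)triphenylphosphorane | CC(I)=P(c1ccccc1)(c1ccccc1)c1ccccc1 | intermediate (not isolated)
22 | (4S,5R)-4-[(2Z)-3-iodobut-2-en-1-yl]-3-methylidene-5-{(1E,5Z)-2-methyl-6-[1-(triethylsilyloxy)cyclopropyl]hepta-1,5-dien-1-yl}oxolan-2-one | C=C1C(=O)O[C@H](/C=C(\C)CC/C=C(/C)C2(O[Si](CC)(CC)CC)CC2)[C@H]1C/C=C(/C)I | intermediate
23 | (4S,5R)-4-[(2Z)-3-iodobut-2-en-1-yl]-3-methylidene-5-{(1E)-2-methyl-4-[(2S,3S)-3-methyl-3-[1-(triethylsilyloxy)cyclopropyl]oxiran-2-yl]but-1-en-1-yl}oxolan-2-one | C=C1C(=O)O[C@H](/C=C(\C)CC[C@@H]3O[C@]3(C)C2(O[Si](CC)(CC)CC)CC2)[C@H]1C/C=C(/C)I | intermediate (not isolated)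
24 | (4S,5R)-5-{(1E,5S)-5-hydroxy-2-methyl-5-[(1R)-1-methyl-2-oxocyclobutyl]pent-1-en-1-yl}-4-[(2Z)-3-iodobut-2-en-1-yl]-3-methylideneoxolan-2-one | C=C1C(=O)O[C@H](/C=C(\C)CC[C@H](O)[C@@]3(C)CCC3=O)[C@H]1C/C=C(/C)I | intermediate
25 | (1S,4E)-5-{(2R,3S)-3-[(2Z)-3-iodobut-2-en-1-yl]-4-methylidene-5-oxooxolan-2-yl}-4-methyl-1-[(1R)-1-methyl-2-oxocyclobutyl]pent-4-en-1-yl acetate | C=C1C(=O)O[C@H](/C=C(\C)CC[C@H](OC(C)=O)[C@@]3(C)CCC3=O)[C@H]1C/C=C(/C)I | intermediate
26 | (1S,2R,3E,7S,8R,12Z)-7-acetoxy-11-hydroxy-8,11-cyclocembra-3,12,15(17)-trien-16,2-olide (C11 epimers) | C=C1C(=O)O[C@@H]2/C=C(\C)CC[C@H](OC(C)=O)[C@@]3(C)CCC3(O)/C(C)=C\C[C@@H]12 | intermediate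
27 | (1S,2R,3E,7S,8R,12Z)-7-acetoxy-8-hydroperoxy-11-oxocembra-3,12,15(17)-trien-16,2-olide | C=C1C(=O)O[C@@H]2/C=C(\C)CC[C@H](OC(C)=O)[C@](C)(OO)CCC(=O)/C(C)=C\C[C@@H]12 | intermediate (not isolated)
28 | (1S,2R,3E,7S,8R,11S,12Z)-7-acetoxy-8,11-epidioxy-11-hydroxycembra-3,12,15(17)-trien-16,2-olide | C=C1C(=O)O[C@@H]2/C=C(\C)CC[C@H](OC(C)=O)[C@@]3(C)CC[C@](O)(OO3)/C(C)=C\C[C@@H]12 | intermediate
29 | (1S,2R,3E,7S,8R,11S,12Z)-7-acetoxy-8,11-epidioxycembra-3,12,15(17)-trien-16,2-olide | C=C1C(=O)O[C@@H]2/C=C(\C)CC[C@H](OC(C)=O)[C@@]3(C)CC[C@H](OO3)/C(C)=C\C[C@@H]12 | target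

**Step count and risks**

Total step count: 16. Longest linear sequence: 16 steps (1 → 29).

Steps most likely to fail:

1. Step 15 (key step). What may go wrong: poor facial discrimination when O2 adds to the planar C8 radical, since only 1,2-induction from C7 is available, or transannular radical addition to the enone outrunning O2 capture. Fallback, polar and stereospecific, setting out from 24 and returning at 28: the ketol would be mesylated (MsCl, Et3N, CH2Cl2) to the mesylate F1 and closed by the Ni/Cr coupling of step 14 to the bicyclic cyclobutanol mesylate F2. KOt-Bu in THF would then trigger a Grob fragmentation of the C8–C11 bond anti-periplanar to the C7–OMs bond. Because 24 descends from the Z enoate, this should give the 14-membered trienone F3 with a 7E alkene. Shi epoxidation with the same L-fructose-derived ketone should give the (7S,8S)-epoxy enone F4. Ethereal H2O2 with catalytic H3PMo12O40 should open the epoxide at tertiary C8 with inversion to the hydroperoxy ketone F5, which should close to the hydroxy peroxyhemiketal F6. Acetylation of the secondary C7–OH (Ac2O, pyridine, 0 °C) leads back to 28.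

2. Step 14. What may go wrong: slow transfer of the alkenyl group to the ketone, so that protodeiodination or oligomerisation overtakes the strained 12-membered closure. Fallback, ring-closing metathesis at C12=C13 in place of carbonyl alkenylation, setting out from 17 and returning at 26: methylenation with Ph3P=CH2 would give the allyl lactone F7. The conditions of step 12 would lead through the epoxide F8 to the ketol F9, and acetylation would give the acetate F10. CH2=C(CH3)MgBr with CeCl3 at −78 °C would add to the cyclobutanone to give the isopropenyl carbinol F11. Ring-closing metathesis with the second-generation Grubbs catalyst under high dilution would close the ring to 26; the Z geometry would then depend on the strain of the bicyclic frame and has to be checked.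

3. Step 12. What may go wrong: weak enantiofacial discrimination by the dioxirane at the hindered Z-trisubstituted alkene, or competing oxidation at C3=C4 or at the alkenyl iodide. Fallback, a hydroxyl-directed metal-peroxide epoxidation in place of the dioxirane, setting out from 22 and returning at 24: Bu4NF in THF would remove the silyl group to give the free alkenylcyclopropanol F12. Hf(OtBu)4 with a chiral C2-symmetric bishydroxamic acid ligand and cumene hydroperoxide (asymmetric epoxidation of tertiary allylic alcohols, in which the cyclopropanol OH binds the metal and confines the oxidant to C7=C8) should give the epoxy cyclopropanol F13. Brief exposure to pyridinium p-toluenesulfonate should rearrange it to 24.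

**Further compounds**

F1 | step 15 | (1S,4E)-5-{(2R,3S)-3-[(2Z)-3-iodobut-2-en-1-yl]-4-methylidene-5-oxooxolan-2-yl}-4-methyl-1-[(1R)-1-methyl-2-oxocyclobutyl]pent-4-en-1-yl methanesulfonate | C=C1C(=O)O[C@H](/C=C(\C)CC[C@H](OS(C)(=O)=O)[C@@]3(C)CCC3=O)[C@H]1C/C=C(/C)I
F2 | step 15 | (1S,2R,3E,7S,8R,12Z)-11-hydroxy-7-(methanesulfonyloxy)-8,11-cyclocembra-3,12,15(17)-trien-16,2-olide (C11 epimers) | C=C1C(=O)O[C@@H]2/C=C(\C)CC[C@H](OS(C)(=O)=O)[C@@]3(C)CCC3(O)/C(C)=C\C[C@@H]12
F3 | step 15 | (1S,2R,3E,7E,12Z)-11-oxocembra-3,7,12,15(17)-tetraen-16,2-olide | C=C1C(=O)O[C@@H]2/C=C(\C)CC/C=C(\C)CCC(=O)/C(C)=C\C[C@@H]12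
F4 | step 15 | (1S,2R,3E,7S,8S,12Z)-7,8-epoxy-11-oxocembra-3,12,15(17)-trien-16,2-olide | C=C1C(=O)O[C@@H]2/C=C(\C)CC[C@@H]3O[C@@]3(C)CCC(=O)/C(C)=C\C[C@@H]12
F5 | step 15 | (1S,2R,3E,7S,8R,12Z)-8-hydroperoxy-7-hydroxy-11-oxocembra-3,12,15(17)-trien-16,2-olide | C=C1C(=O)O[C@@H]2/C=C(\C)CC[C@H](O)[C@](C)(OO)CCC(=O)/C(C)=C\C[C@@H]12
F6 | step 15 | (1S,2R,3E,7S,8R,11S,12Z)-8,11-epidioxy-7,11-dihydroxycembra-3,12,15(17)-trien-16,2-olide | C=C1C(=O)O[C@@H]2/C=C(\C)CC[C@H](O)[C@@]3(C)CC[C@](O)(OO3)/C(C)=C\C[C@@H]12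
F7 | step 14 | (4S,5R)-3-methylidene-5-{(1E,5Z)-2-methyl-6-[1-(triethylsilyloxy)cyclopropyl]hepta-1,5-dien-1-yl}-4-(prop-2-en-1-yl)oxolan-2-one | C=C1C(=O)O[C@H](/C=C(\C)CC/C=C(/C)C2(O[Si](CC)(CC)CC)CC2)[C@H]1CC=C
F8 | step 14 | (4S,5R)-3-methylidene-5-{(1E)-2-methyl-4-[(2S,3S)-3-methyl-3-[1-(triethylsilyloxy)cyclopropyl]oxiran-2-yl]but-1-en-1-yl}-4-(prop-2-en-1-yl)oxolan-2-one | C=C1C(=O)O[C@H](/C=C(\C)CC[C@@H]3O[C@]3(C)C2(O[Si](CC)(CC)CC)CC2)[C@H]1CC=C
F9 | step 14 | (4S,5R)-5-{(1E,5S)-5-hydroxy-2-methyl-5-[(1R)-1-methyl-2-oxocyclobutyl]pent-1-en-1-yl}-3-methylidene-4-(prop-2-en-1-yl)oxolan-2-one | C=C1C(=O)O[C@H](/C=C(\C)CC[C@H](O)[C@@]3(C)CCC3=O)[C@H]1CC=C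
F10 | step 14 | (1S,4E)-4-methyl-1-[(1R)-1-methyl-2-oxocyclobutyl]-5-[(2R,3S)-4-methylidene-5-oxo-3-(prop-2-en-1-yl)oxolan-2-yl]pent-4-en-1-yl acetate | C=C1C(=O)O[C@H](/C=C(\C)CC[C@H](OC(C)=O)[C@@]3(C)CCC3=O)[C@H]1CC=C
F11 | step 14 | (1S,4E)-1-[(1R)-2-hydroxy-1-methyl-2-(prop-1-en-2-yl)cyclobutyl]-4-methyl-5-[(2R,3S)-4-methylidene-5-oxo-3-(prop-2-en-1-yl)oxolan-2-yl]pent-4-en-1-yl acetate (carbinol epimers) | C=C1C(=O)O[C@H](/C=C(\C)CC[C@H](OC(C)=O)[C@@]3(C)CCC3(O)C(C)=C)[C@H]1CC=C
F12 | step 12 | (4S,5R)-5-[(1E,5Z)-6-(1-hydroxycyclopropyl)-2-methylhepta-1,5-dien-1-yl]-4-[(2Z)-3-iodobut-2-en-1-yl]-3-methylideneoxolan-2-one | C=C1C(=O)O[C@H](/C=C(\C)CC/C=C(/C)C2(O)CC2)[C@H]1C/C=C(/C)I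
F13 | step 12 | (4S,5R)-5-{(1E)-4-[(2S,3S)-3-(1-hydroxycyclopropyl)-3-methyloxiran-2-yl]-2-methylbut-1-en-1-yl}-4-[(2Z)-3-iodobut-2-en-1-yl]-3-methylideneoxolan-2-one | C=C1C(=O)O[C@H](/C=C(\C)CC[C@@H]3O[C@]3(C)C2(O)CC2)[C@H]1C/C=C(/C)I
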